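**Plan**
1. Retrosynthesis: the 2(5H)-furanone ring O1–C2(=O)–C3H=C4(CH2OH)–C5H is cut at C2–C3 and C4–C5 (and at the lactone bond O1–C2). This unravels it into three π-components: the C3≡C4 triple bond of propargyl alcohol, carbon monoxide (C2) and the C5=O1 carbonyl of a C19 tetraene aldehyde.
2. Enabling feature: every ring atom is a carbonyl, olefin or carbinol atom, and the C3=C4 olefin lies between the lactone carbonyl and the only stereocentre C5. This is the pattern of a hetero-Pauson–Khand (2+2+1) product; C3 carries H, so a SiMe3 placeholder can steer the regiochemistry and leave again.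
3. The side chain is cut at C2'=C3' (Z-selective Wittig of an α-silyloxy ketone) and at C4'–C5' (acetoacetic ester alkylation by an ω-oxygenated farnesyl bromide).
4. Forward: (E,E)-farnesyl acetate → SeO2 ω-hydroxylation → bromide → β-keto ester alkylation and decarboxylation → Wittig → aldehyde. The only ring is made last from aldehyde, silylalkyne and CO on nickel, then all silicon is removed.
5. Stereochemistry: 6'E,10'E come from farnesol, 14'E from the SeO2 ene/[2,3] sequence, 2'Z from the α-alkoxy ketone Wittig, and C5 (R) from the chiral phosphine on nickel in the oxidative cyclization.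

Key step: step 11

Remark: TBS = tert-butyldimethylsilyl. Which phosphine antipode gives the (5R) lactone has to be fixed in a trial run; the route is written with (+)-neomenthyldiphenylphosphine [(+)-NMDPP], and both antipodes are available.

**Route**

Step 1
Reactants: 1 (2E,6E)-farnesyl acetate
Product: 2 (2E,6E,10E)-12-hydroxy-3,7,11-trimethyldodeca-2,6,10-trien-1-yl acetate
Conditions: SeO2 (0.1 equiv), t-BuOOH (70% aq., 3 equiv), salicylic acid (0.1 equiv), CH2Cl2, rt
Reagents that add atoms: tert-butyl hydroperoxide CC(C)(C)OO (terminal oxidant; the oxygen is relayed by catalytic selenium dioxide O=[Se]=O)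
Why: SeO2/t-BuOOH allylic oxidation (ene reaction, then [2,3]-sigmatropic shift) attacks the most electron-rich, least hindered terminal isopropylidene group and should give the (E)-allylic alcohol, the acetate deactivating the C2 olefin.

Step 2
Reactants: 2 (2E,6E,10E)-12-hydroxy-3,7,11-trimethyldodeca-2,6,10-trien-1-yl acetate
Product: 3 (2E,6E,10E)-12-(TBSO)-3,7,11-trimethyldodeca-2,6,10-trien-1-yl acetate
Conditions: TBSCl, imidazole, DMF, 0 °C → rt
Reagents that add atoms: tert-butyldimethylsilyl chloride CC(C)(C)[Si](C)(C)Cl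
Why: Standard silylation of the primary allylic alcohol; TBS is chosen so that all silicon can leave together at the end.

Step 3
Reactants: 3 (2E,6E,10E)-12-(TBSO)-3,7,11-trimethyldodeca-2,6,10-trien-1-yl acetate
Product: 4 (2E,6E,10E)-12-(TBSO)-3,7,11-trimethyldodeca-2,6,10-trien-1-ol
Conditions: K2CO3 (cat.), MeOH, 0 °C → rt
Reagents that add atoms: none
Why: Base-catalysed transesterification (methanolysis) removes the acetate and leaves the silyl ether untouched.

Step 4
Reactants: 4 (2E,6E,10E)-12-(TBSO)-3,7,11-trimethyldodeca-2,6,10-trien-1-ol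
Product: 5 (2E,6E,10E)-1-bromo-12-(TBSO)-3,7,11-trimethyldodeca-2,6,10-triene
Conditions: CBr4, PPh3, CH2Cl2, −20 → 0 °C; used crude
Reagents that add atoms: carbon tetrabromide BrC(Br)(Br)Br
Why: Appel reaction; SN2 displacement at the primary allylic carbon under neutral conditions keeps the 2E geometry and the silyl ether.

Step 5
Reactants: 6 (tert-butyldimethylsilyloxy)acetaldehyde; 7 ethyl diazoacetate
Product: 8 ethyl 4-(TBSO)-3-oxobutanoate
Conditions: SnCl2 (10 mol %), CH2Cl2, rt
Reagents that add atoms: none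
Why: Roskamp reaction; Lewis acid-catalysed addition of the diazo ester to the aldehyde, 1,2-hydride shift and loss of N2 give the β-keto ester directly.

Step 6
Reactants: 5 (2E,6E,10E)-1-bromo-12-(TBSO)-3,7,11-trimethyldodeca-2,6,10-triene; 8 ethyl 4-(TBSO)-3-oxobutanoate
Product: 9 ethyl (4E,8E,12E)-14-(TBSO)-2-[(TBSO)acetyl]-5,9,13-trimethyltetradeca-4,8,12-trienoate (racemic at C2)
Conditions: K2CO3, acetone, 50 °C
Reagents that add atoms: none
Why: Acetoacetic ester alkylation; the doubly stabilised enolate is C-alkylated by the primary allylic bromide (SN2), which forms the C4'–C5' bond without touching any olefin geometry.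

Step 7
Reactants: 9 ethyl (4E,8E,12E)-14-(TBSO)-2-[(TBSO)acetyl]-5,9,13-trimethyltetradeca-4,8,12-trienoate
Product: 11 (5E,9E,13E)-1,15-bis(TBSO)-6,10,14-trimethylpentadeca-5,9,13-trien-2-one, via β-keto acid 10 (not isolated)
Conditions: LiOH, THF/MeOH/H2O, 0 °C → rt; then 1 M HCl to pH 4, 40 °C
Reagents that add atoms: none
Why: Ketonic hydrolysis; saponification with dilute base and decarboxylation of the β-keto acid through its six-membered transition state should give the α-silyloxy ketone under conditions mild enough for both TBS ethers.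

Step 8
Reactants: 11 (5E,9E,13E)-1,15-bis(TBSO)-6,10,14-trimethylpentadeca-5,9,13-trien-2-one; 12 [2-(1,3-dioxolan-2-yl)ethyl]triphenylphosphonium bromide
Product: 14 2-[(2Z,6E,10E,14E)-16-(TBSO)-3-(TBSO-methyl)-7,11,15-trimethylhexadeca-2,6,10,14-tetraen-1-yl]-1,3-dioxolane, via ylide 13 (not isolated)
Conditions: 12, KHMDS, THF, −78 → 0 °C; then 11, −78 °C → rt
Reagents that add atoms: none
Why: Wittig reaction; non-stabilised ylides add to α-alkoxy and α-silyloxy ketones so that the CH2O group ends up cis to the new chain, which should give the 2Z trisubstituted olefin with the masked aldehyde in place.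

Step 9
Reactants: 15 3-(trimethylsilyl)prop-2-yn-1-ol
Product: 16 tert-butyldimethyl{[3-(trimethylsilyl)prop-2-yn-1-yl]oxy}silane
Conditions: TBSCl, imidazole, CH2Cl2, rt
Reagents that add atoms: tert-butyldimethylsilyl chloride CC(C)(C)[Si](C)(C)Cl
Why: Standard silylation; the C-silyl group is already in place as the regiochemical placeholder for the key step.

Step 10
Reactants: 14 2-[(2Z,6E,10E,14E)-16-(TBSO)-3-(TBSO-methyl)-7,11,15-trimethylhexadeca-2,6,10,14-tetraen-1-yl]-1,3-dioxolane
Product: 18 (3Z,7E,11E,15E)-17-(TBSO)-4-(TBSO-methyl)-8,12,16-trimethylheptadeca-3,7,11,15-tetraenal, via collidinium salt 17 (not isolated)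
Conditions: TESOTf, 2,4,6-collidine, CH2Cl2, 0 °C; then H2O, 0 °C → rt; used at once
Reagents that add atoms: water O
Why: Silyl triflate/collidine acetal cleavage; the aldehyde acetal is opened to a pyridinium-type salt that water hydrolyses at near-neutral pH, which should spare the TBS ethers and keep the β,γ-olefin out of conjugation.

Step 11
Reactants: 18 (3Z,7E,11E,15E)-17-(TBSO)-4-(TBSO-methyl)-8,12,16-trimethylheptadeca-3,7,11,15-tetraenal; 16 tert-butyldimethyl{[3-(trimethylsilyl)prop-2-yn-1-yl]oxy}silane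
Product: 20 (5R)-4-(TBSO-methyl)-5-[(2Z,6E,10E,14E)-16-(TBSO)-3-(TBSO-methyl)-7,11,15-trimethylhexadeca-2,6,10,14-tetraen-1-yl]-3-(trimethylsilyl)furan-2(5H)-one, via oxanickelacyclopentene 19 (not isolated)
Conditions: Ni(cod)2 (1.1 equiv), (+)-NMDPP (1.1 equiv), 16 (1.5 equiv), toluene, 0 °C → rt; then CO (1 atm), rt
Reagents that add atoms: carbon monoxide [C-]#[O+]
Why: Proposed new method: the chiral phosphine–Ni(0) fragment binds aldehyde 18 and silylalkyne 16 and couples them by oxidative cyclization (C4–C5 bond) to the five-membered oxanickelacyclopentene 19, whose Ni–C3 (or Ni–O) bond then inserts CO, and reductive elimination closes the lactone (C2–C3 and O1–C2 bonds) while Ni(0) leaves as its carbonyl complex. The closest known reaction types are the Ni(0)-promoted oxidative cyclization of alkynes with aldehydes that underlies nickel-catalysed reductive couplings (such nickeladihydrofurans are isolable), the nickel-catalysed aza-Pauson–Khand reaction of imines, alkynes and CO, and the Ti-, Mo- and Ru-mediated hetero-Pauson–Khand reactions of tethered ynals; an intermolecular, enantioselective aldehyde/alkyne/CO version on an aliphatic aldehyde is the extrapolation. The butenolide ring is closed in a (2+2+1) mode: a five-membered metallacycle is assembled from the two π-components and contracted onto the CO carbon by carbonylative reductive elimination. C5 is the only new stereocentre; it should be fixed in the oxidative cyclization, where the neomenthyl phosphine on nickel differentiates the two faces of the η2-bound aldehyde (reagent control), and it is not touched afterwards because CO is admitted only once the metallacycle has formed. The step needs regioselectivity (C5 must bond to the CH2O-bearing alkyne carbon), secured by the SiMe3 group, which for steric and electronic reasons stays on the nickel-bound carbon; chemoselectivity for the alkyne over the four trisubstituted alkenes, which bind Ni(0) far more weakly; and integrity of the β,γ-unsaturated aldehyde, served by neutral conditions at room temperature.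

Step 12
Reactants: 20 (5R)-4-(TBSO-methyl)-5-[(2Z,6E,10E,14E)-16-(TBSO)-3-(TBSO-methyl)-7,11,15-trimethylhexadeca-2,6,10,14-tetraen-1-yl]-3-(trimethylsilyl)furan-2(5H)-one
Product: 21 hippolide F, (5R)-4-(hydroxymethyl)-5-[(2Z,6E,10E,14E)-16-hydroxy-3-(hydroxymethyl)-7,11,15-trimethylhexadeca-2,6,10,14-tetraen-1-yl]furan-2(5H)-one
Conditions: TBAF, AcOH (1:1, excess), THF, 0 °C → rt
Reagents that add atoms: none
Why: Fluoride cleaves the three O–Si bonds and the C3–Si bond, the latter activated as a vinylsilane α to the lactone carbonyl (protodesilylation), while the AcOH buffer should keep the acidic C5–H from enolising.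

**Compound list**
1 | (2E,6E)-farnesyl acetate, (2E,6E)-3,7,11-trimethyldodeca-2,6,10-trien-1-yl acetate | CC(C)=CCC/C(C)=C/CC/C(C)=C/COC(C)=O | starting material
2 | (2E,6E,10E)-12-hydroxy-3,7,11-trimethyldodeca-2,6,10-trien-1-yl acetate | C/C(=C\CC/C(C)=C/CC/C(C)=C/COC(C)=O)CO | intermediate
3 | (2E,6E,10E)-12-(TBSO)-3,7,11-trimethyldodeca-2,6,10-trien-1-yl acetate | C/C(=C\CC/C(C)=C/CC/C(C)=C/COC(C)=O)CO[Si](C)(C)C(C)(C)C | intermediate
4 | (2E,6E,10E)-12-(TBSO)-3,7,11-trimethyldodeca-2,6,10-trien-1-ol | C/C(=C\CC/C(C)=C/CC/C(C)=C/CO)CO[Si](C)(C)C(C)(C)C | intermediate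
5 | (2E,6E,10E)-1-bromo-12-(TBSO)-3,7,11-trimethyldodeca-2,6,10-triene | C/C(=C\CC/C(C)=C/CC/C(C)=C/CBr)CO[Si](C)(C)C(C)(C)C | intermediate
6 | (tert-butyldimethylsilyloxy)acetaldehyde | O=CCO[Si](C)(C)C(C)(C)C | starting material
7 | ethyl diazoacetate | CCOC(=O)C=[N+]=[N-] | starting material
8 | ethyl 4-(TBSO)-3-oxobutanoate | CCOC(=O)CC(=O)CO[Si](C)(C)C(C)(C)C | intermediate
9 | ethyl (4E,8E,12E)-14-(TBSO)-2-[(TBSO)acetyl]-5,9,13-trimethyltetradeca-4,8,12-trienoate, racemic at C2 | C/C(=C\CC/C(C)=C/CC/C(C)=C/CC(C(=O)OCC)C(=O)CO[Si](C)(C)C(C)(C)C)CO[Si](C)(C)C(C)(C)C | intermediate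
10 | (4E,8E,12E)-14-(TBSO)-2-[(TBSO)acetyl]-5,9,13-trimethyltetradeca-4,8,12-trienoic acid (β-keto acid, not isolated) | C/C(=C\CC/C(C)=C/CC/C(C)=C/CC(C(=O)O)C(=O)CO[Si](C)(C)C(C)(C)C)CO[Si](C)(C)C(C)(C)C | intermediate
11 | (5E,9E,13E)-1,15-bis(TBSO)-6,10,14-trimethylpentadeca-5,9,13-trien-2-one | C/C(=C\CC/C(C)=C/CC/C(C)=C/CCC(=O)CO[Si](C)(C)C(C)(C)C)CO[Si](C)(C)C(C)(C)C | intermediate
12 | [2-(1,3-dioxolan-2-yl)ethyl]triphenylphosphonium bromide | [Br-].C1COC(CC[P+](c2ccccc2)(c2ccccc2)c2ccccc2)O1 | starting material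
13 | [2-(1,3-dioxolan-2-yl)ethylidene]triphenylphosphorane (ylide, not isolated) | C1COC(CC=P(c2ccccc2)(c2ccccc2)c2ccccc2)O1 | intermediate
14 | 2-[(2Z,6E,10E,14E)-16-(TBSO)-3-(TBSO-methyl)-7,11,15-trimethylhexadeca-2,6,10,14-tetraen-1-yl]-1,3-dioxolane | C/C(=C\CC/C(C)=C/CC/C(C)=C/CC/C(=C/CC1OCCO1)CO[Si](C)(C)C(C)(C)C)CO[Si](C)(C)C(C)(C)C | intermediate
15 | 3-(trimethylsilyl)prop-2-yn-1-ol | C[Si](C)(C)C#CCO | starting material
16 | tert-butyldimethyl{[3-(trimethylsilyl)prop-2-yn-1-yl]oxy}silane | C[Si](C)(C)C#CCO[Si](C)(C)C(C)(C)C | intermediate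
17 | 1-{(3Z,7E,11E,15E)-17-(TBSO)-4-(TBSO-methyl)-8,12,16-trimethyl-1-[2-(triethylsilyloxy)ethoxy]heptadeca-3,7,11,15-tetraen-1-yl}-2,4,6-trimethylpyridinium triflate (not isolated) | C/C(=C\CC/C(C)=C/CC/C(C)=C/CC/C(=C/CC(OCCO[Si](CC)(CC)CC)[n+]1c(C)cc(C)cc1C)CO[Si](C)(C)C(C)(C)C)CO[Si](C)(C)C(C)(C)C.[O-]S(=O)(=O)C(F)(F)F | intermediate
18 | (3Z,7E,11E,15E)-17-(TBSO)-4-(TBSO-methyl)-8,12,16-trimethylheptadeca-3,7,11,15-tetraenal | C/C(=C\CC/C(C)=C/CC/C(C)=C/CC/C(=C/CC=O)CO[Si](C)(C)C(C)(C)C)CO[Si](C)(C)C(C)(C)C | intermediate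
19 | (5R)-1-oxa-2-nickelacyclopent-3-ene: Ni (carrying (+)-NMDPP) bound to O1 and to C3(SiMe3), C4 bearing CH2OTBS, C5 bearing the tetraenyl chain (not isolated) | C/C(=C\CC/C(C)=C/CC/C(C)=C/CC/C(=C/C[C@H]1O[Ni-]([P+](c2ccccc2)(c2ccccc2)[C@H]2C[C@H](C)CC[C@H]2C(C)C)C([Si](C)(C)C)=C1CO[Si](C)(C)C(C)(C)C)CO[Si](C)(C)C(C)(C)C)CO[Si](C)(C)C(C)(C)C | intermediate
20 | (5R)-4-(TBSO-methyl)-5-[(2Z,6E,10E,14E)-16-(TBSO)-3-(TBSO-methyl)-7,11,15-trimethylhexadeca-2,6,10,14-tetraen-1-yl]-3-(trimethylsilyl)furan-2(5H)-one | C/C(=C\CC/C(C)=C/CC/C(C)=C/CC/C(=C/C[C@H]1OC(=O)C([Si](C)(C)C)=C1CO[Si](C)(C)C(C)(C)C)CO[Si](C)(C)C(C)(C)C)CO[Si](C)(C)C(C)(C)C | intermediate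
21 | hippolide F, (5R)-4-(hydroxymethyl)-5-[(2Z,6E,10E,14E)-16-hydroxy-3-(hydroxymethyl)-7,11,15-trimethylhexadeca-2,6,10,14-tetraen-1-yl]furan-2(5H)-one | C/C(=C\CC/C(C)=C/CC/C(C)=C/CC/C(=C/C[C@H]1OC(=O)C=C1CO)CO)CO | target

**Count**
Total steps: 12. Longest linear sequence: 10 (steps 1–4, 6–8, 10–12 from farnesyl acetate).

**Steps most likely to fail**

Step 11 (proposed new method). Alkyne oligomerisation or nickel-induced isomerisation of the β,γ-unsaturated aldehyde may outrun the oxidative cyclization. The carbonylative reductive elimination may stall at the metallacycle, and facial selection at the aldehyde by the monodentate phosphine may be poor. Fallback by known chemistry, from 18 back to 21: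
- Methyl 4-hydroxybut-2-ynoate is hydroiodinated (NaI, AcOH, anti addition) to methyl (2Z)-4-hydroxy-3-iodobut-2-enoate F1.
- F1 is silylated (TBSCl, imidazole) to methyl (2Z)-4-(TBSO)-3-iodobut-2-enoate F2.
- An asymmetric Nozaki–Hiyama–Kishi coupling of F2 with 18 (CrCl2, cat. NiCl2, chiral sulfonamide–oxazoline ligand, Et3N, THF/MeCN) forms the C4–C5 bond and should give the (Z)-γ-hydroxy enoate F3.
- F3 lactonises in the flask to the silicon-free tris-TBS butenolide F4.
- HF·pyridine (THF/pyridine) then gives 21.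

Step 12. The C3–Si bond may cleave too slowly under buffered fluoride. Under more basic fluoride, C5 may epimerise through the 2-oxidofuran and the ring olefin may migrate. Fallback from 20 to 21, which separates the two kinds of silicon bond:
- HF·pyridine first removes only the three O–TBS groups under acidic conditions, where C5–H is not enolised, giving the C3-silylated triol F5.
- The freed C4–CH2OH then serves as internal acceptor for the C3 silicon (1,4 C→O silyl shift) on brief treatment with AcOH-buffered TBAF at 0 °C, giving 21.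

Step 10. The β,γ-double bond may move into conjugation with the new aldehyde, or the allylic silyl ethers may be lost during acetal cleavage. Fallback from 11 back to 18, which makes the aldehyde by oxidation instead of acetal cleavage:
- [3-(4-Methoxybenzyloxy)propyl]triphenylphosphonium bromide F6 is made from 1-[(3-bromopropoxy)methyl]-4-methoxybenzene and PPh3.
- F6 is deprotonated (KHMDS) to ylide F7 and condensed with 11 as in step 8 to the PMB ether F8.
- DDQ (CH2Cl2, pH 7 buffer) frees the homoallylic alcohol F9.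
- Dess–Martin periodinane (NaHCO3, CH2Cl2) oxidises F9 to 18.

**Further compounds**
F1 | step 11 | methyl (2Z)-4-hydroxy-3-iodobut-2-enoate | COC(=O)/C=C(\I)CO
F2 | step 11 | methyl (2Z)-4-(TBSO)-3-iodobut-2-enoate | COC(=O)/C=C(\I)CO[Si](C)(C)C(C)(C)C
F3 | step 11 | methyl (2Z,4R,6Z,10E,14E,18E)-20-(TBSO)-4-hydroxy-3,7-bis(TBSO-methyl)-11,15,19-trimethylicosa-2,6,10,14,18-pentaenoate (not isolated) | C/C(=C\CC/C(C)=C/CC/C(C)=C/CC/C(=C/C[C@@H](O)/C(CO[Si](C)(C)C(C)(C)C)=C\C(=O)OC)CO[Si](C)(C)C(C)(C)C)CO[Si](C)(C)C(C)(C)C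
F4 | step 11 | (5R)-4-(TBSO-methyl)-5-[(2Z,6E,10E,14E)-16-(TBSO)-3-(TBSO-methyl)-7,11,15-trimethylhexadeca-2,6,10,14-tetraen-1-yl]furan-2(5H)-one | C/C(=C\CC/C(C)=C/CC/C(C)=C/CC/C(=C/C[C@H]1OC(=O)C=C1CO[Si](C)(C)C(C)(C)C)CO[Si](C)(C)C(C)(C)C)CO[Si](C)(C)C(C)(C)C
F5 | step 12 | (5R)-4-(hydroxymethyl)-5-[(2Z,6E,10E,14E)-16-hydroxy-3-(hydroxymethyl)-7,11,15-trimethylhexadeca-2,6,10,14-tetraen-1-yl]-3-(trimethylsilyl)furan-2(5H)-one | C/C(=C\CC/C(C)=C/CC/C(C)=C/CC/C(=C/C[C@H]1OC(=O)C([Si](C)(C)C)=C1CO)CO)CO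
F6 | step 10 | [3-(4-methoxybenzyloxy)propyl]triphenylphosphonium bromide | [Br-].COc1ccc(COCCC[P+](c2ccccc2)(c2ccccc2)c2ccccc2)cc1
F7 | step 10 | [3-(4-methoxybenzyloxy)propylidene]triphenylphosphorane (not isolated) | COc1ccc(COCCC=P(c2ccccc2)(c2ccccc2)c2ccccc2)cc1
F8 | step 10 | 1-({[(3Z,7E,11E,15E)-17-(TBSO)-4-(TBSO-methyl)-8,12,16-trimethylheptadeca-3,7,11,15-tetraen-1-yl]oxy}methyl)-4-methoxybenzene | C/C(=C\CC/C(C)=C/CC/C(C)=C/CC/C(=C/CCOCc1ccc(OC)cc1)CO[Si](C)(C)C(C)(C)C)CO[Si](C)(C)C(C)(C)C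
F9 | step 10 | (3Z,7E,11E,15E)-17-(TBSO)-4-(TBSO-methyl)-8,12,16-trimethylheptadeca-3,7,11,15-tetraen-1-ol | C/C(=C\CC/C(C)=C/CC/C(C)=C/CC/C(=C/CCO)CO[Si](C)(C)C(C)(C)C)CO[Si](C)(C)C(C)(C)C
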